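**Retrosynthetic overview**
1. Target 10 ⇒ furyl glycolate 6: the tertiary C2–OH bond is disconnected to water. In the forward sense water adds to the hexadecyl-bearing furan carbon of a furfuryl cation, and the opened chain closes C1–C2 in the same flask (enantioselective oxa-Piancatelli); the furan oxygen becomes the ketone.
2. 6 ⇒ 2-hexadecylfuran 4 + methyl glyoxylate 5 (Friedel–Crafts hydroxyalkylation at the free furan α-position).
3. 4 ⇒ furan 1 + 1-bromohexadecane 2 (C2-lithiation, alkylation).
4. Rings: the furan is bought and consumed; the cyclopentenone, the only ring of the target, is formed last.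

Assumption: methyl glyoxylate 5 is bought as the monomer solution and distilled just before use; step 3 is written for the catalyst enantiomer that gives (1R,2R)-10.

**Step 1**
Reactants: 1 furan; 2 1-bromohexadecane
Product: 4 2-hexadecylfuran, via 2-furyllithium 3 (not isolated)
Conditions: 1 (1.3 equiv), n-BuLi (1.1 equiv), THF, 0 °C to rt, 2 h; then 2 (1.0 equiv), 0 °C to 50 °C, 12 h
Reagents that add atoms: none
Why: n-BuLi metalates furan selectively at C2 and the 2-furyllithium is alkylated by the primary bromide in an SN2 reaction (heteroaryl lithiation/alkylation); no stereocenter is formed.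

**Step 2**
Reactants: 4 2-hexadecylfuran; 5 methyl glyoxylate
Product: 6 methyl 2-(5-hexadecylfuran-2-yl)-2-hydroxyacetate (racemic)
Conditions: 5 (1.5 equiv), Yb(OTf)3 (5 mol%), CH2Cl2, −20 °C to 0 °C
Reagents that add atoms: none
Why: Friedel–Crafts hydroxyalkylation, in which the chelated glyoxylate aldehyde is attacked by the only free, most nucleophilic α-position of the 2-alkylfuran; the carbinol center is left racemic on purpose because step 3 erases it by ionisation.

**Step 3**
Reactants: 6 methyl 2-(5-hexadecylfuran-2-yl)-2-hydroxyacetate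
Product: 10 methyl (1R,2R)-2-hexadecyl-2-hydroxy-5-oxocyclopent-3-ene-1-carboxylate (target), via furfuryl cation 7 (not isolated), via hemiketal 8 (not isolated), via ring-opened enol 9 (not isolated)
Conditions: 3,3'-bis(2,4,6-triisopropylphenyl)-1,1'-binaphthyl-2,2'-diyl N-triflylphosphoramide (5 mol%, the enantiomer that delivers 10), H2O (5 equiv), toluene, 30 °C; short silica plug, no base
Reagents that add atoms: water, O
Why: Proposed new method: a catalytic enantioselective oxa-Piancatelli rearrangement of a furyl glycolate with water. The strong chiral Brønsted acid ionises the carbinol to cation 7 (the same ionisation that gives bis-furyl acetates as by-products in glyoxylate Friedel–Crafts reactions). Water adds to the hexadecyl-bearing C5 and forms the tertiary C–O bond. Hemiketal 8 opens to the Z-enol 9, whose O-protonated hydroxypentadienyl cation is held by two hydrogen bonds (enol OH and carbonyl) in the chiral anion pocket and closes by conrotatory 4π electrocyclisation (equivalently an enol–ketone aldol). The catalyst fixes the sense of rotation and so sets C2 as R, converting both enantiomers of 6 into one product. C1 then equilibrates through the β-keto ester enol to the more stable epimer, with CO2Me anti to hexadecyl and hydrogen-bonded to the cis OH (1R). Closest known reactions: the chiral-phosphoric-acid-catalysed aza-Piancatelli rearrangement of furylcarbinols with anilines, the racemic Piancatelli rearrangement of 5-methyl-2-furylcarbinols, and N-triflylphosphoramide-catalysed enantioselective Nazarov cyclisations.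

**Compound list**
1 | furan | c1ccoc1 | starting material
2 | 1-bromohexadecane | CCCCCCCCCCCCCCCCBr | starting material
3 | 2-furyllithium | [Li]c1ccco1 | intermediate
4 | 2-hexadecylfuran | CCCCCCCCCCCCCCCCc1ccco1 | intermediate
5 | methyl glyoxylate (methyl 2-oxoacetate) | COC(=O)C=O | starting material
6 | methyl 2-(5-hexadecylfuran-2-yl)-2-hydroxyacetate (racemic) | CCCCCCCCCCCCCCCCc1ccc(C(O)C(=O)OC)o1 | intermediate
7 | furfuryl cation, 1-(5-hexadecylfuran-2-yl)-2-methoxy-2-oxoethylium, ion-paired with the catalyst anion | CCCCCCCCCCCCCCCCc1ccc([CH+]C(=O)OC)o1 | intermediate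
8 | hemiketal, methyl 2-(5-hexadecyl-5-hydroxyfuran-2(5H)-ylidene)acetate (racemic at C5, exocyclic alkene geometry not controlled) | CCCCCCCCCCCCCCCCC1(O)C=CC(=CC(=O)OC)O1 | intermediate
9 | ring-opened enol, methyl (2Z,4Z)-3-hydroxy-6-oxodocosa-2,4-dienoate | CCCCCCCCCCCCCCCCC(=O)/C=C\C(O)=C\C(=O)OC | intermediate
10 | methyl (1R,2R)-2-hexadecyl-2-hydroxy-5-oxocyclopent-3-ene-1-carboxylate (untenone A structure; OH cis to CO2Me, hexadecyl trans) | CCCCCCCCCCCCCCCC[C@@]1(O)C=CC(=O)[C@@H]1C(=O)OC | target

**Total step count:** 3. **Longest linear sequence:** 3 steps (1 → 4 → 6 → 10).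

**Steps most likely to fail**

Step 3 (the proposed new step, highest risk). Possible failures:
- ionisation of the ester-substituted carbinol is slow;
- a racemic background aldol of the neutral Z-enedione (keto tautomer of 9) competes;
- acid dehydrates 10 to the cyclopentadienone, which dimerises;
- retro-aldol erodes the enantiomeric purity.

Fallback with known chemistry, setting out from 6 and returning at 10. Compound 6 is acetylated (Ac2O, pyridine, cat. DMAP, CH2Cl2) to methyl 2-acetoxy-2-(5-hexadecylfuran-2-yl)acetate F4. SmI2 (2.5 equiv, THF/MeOH, −78 °C) cleaves the α-acetoxy group to give methyl 2-(5-hexadecylfuran-2-yl)acetate F5. mCPBA (CH2Cl2, 0 °C) opens the furan oxidatively to methyl (4Z)-3,6-dioxodocos-4-enoate F6, the keto tautomer of 9. Brief exposure to catalytic Et3N in CH2Cl2 closes it by the established biomimetic intramolecular aldol to the racemic cyclopentenone F7. Preparative HPLC on an amylose tris(3,5-dimethylphenylcarbamate) phase (hexane/i-PrOH) then delivers 10.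

Step 2. Possible failures: the product glycolate ionises and alkylates a second furan (bis-furyl acetate), or the furan oligomerises under the Lewis acid. Fallback setting out from 4 and returning at 6. Compound 4 is lithiated at C5 (n-BuLi, THF, 0 °C) to (5-hexadecylfuran-2-yl)lithium F2. This is added to excess dimethyl oxalate at −78 °C to give methyl 2-(5-hexadecylfuran-2-yl)-2-oxoacetate F3. NaBH4 (MeOH, −20 °C) reduces the ketone chemoselectively to racemic 6.

Step 1. Possible failures: E2 elimination of the long-chain bromide to 1-hexadecene, or incomplete alkylation of the furyllithium. Fallback setting out from 1 and returning at 4. Furan 1 is acylated with palmitic anhydride (BF3·OEt2, 10 mol%, CH2Cl2, 0 °C to rt) to 1-(furan-2-yl)hexadecan-1-one F1. Wolff–Kishner reduction (N2H4·H2O, KOH, diethylene glycol, 130 °C then 200 °C) gives 4.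

**Further compounds**
F1 | step 1 | 1-(furan-2-yl)hexadecan-1-one | CCCCCCCCCCCCCCCC(=O)c1ccco1
F2 | step 2 | (5-hexadecylfuran-2-yl)lithium | [Li]c1ccc(CCCCCCCCCCCCCCCC)o1
F3 | step 2 | methyl 2-(5-hexadecylfuran-2-yl)-2-oxoacetate | CCCCCCCCCCCCCCCCc1ccc(C(=O)C(=O)OC)o1
F4 | step 3 | methyl 2-acetoxy-2-(5-hexadecylfuran-2-yl)acetate (racemic) | CCCCCCCCCCCCCCCCc1ccc(C(OC(C)=O)C(=O)OC)o1
F5 | step 3 | methyl 2-(5-hexadecylfuran-2-yl)acetate | CCCCCCCCCCCCCCCCc1ccc(CC(=O)OC)o1
F6 | step 3 | methyl (4Z)-3,6-dioxodocos-4-enoate | CCCCCCCCCCCCCCCCC(=O)/C=C\C(=O)CC(=O)OC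
F7 | step 3 | racemic methyl 2-hexadecyl-2-hydroxy-5-oxocyclopent-3-ene-1-carboxylate, 1:1 mixture of the (1R,2R) and (1S,2S) forms | CCCCCCCCCCCCCCCC[C@@]1(O)C=CC(=O)[C@@H]1C(=O)OC.CCCCCCCCCCCCCCCC[C@]1(O)C=CC(=O)[C@H]1C(=O)OC
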